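Ring A of this ent-labdane (labdane numbering: ring A = C1–C5/C10, ring B = C5–C10) is closed at C2–C3 by enol ether–olefin ring-closing metathesis. The step exploits that C2 is the only oxygenated ring carbon and that C3 is a methylene flanked by the quaternary gem-dimethyl C4: a 1,1-dimethylallyl group on C5 supplies C4 and C3, and an acetate arm on the quaternary C10, methylenated to a 2-methoxyallyl group, supplies C1 and C2 with the oxygen already in place. The precursor is a monocyclic ring B silyl enol ether with these two arms trans; ethene is expelled and a masked 2-ketone results.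

Key step: step 6

Remark: 3,3-dimethylpent-4-enal (1) is taken as a catalogue aldehyde (otherwise one i-Bu2AlH reduction away from bulk methyl 3,3-dimethylpent-4-enoate); atoms are named in labdane numbering throughout.

Step 1
Reactants: 1 3,3-dimethylpent-4-enal; 2 but-3-en-2-one
Product: 4 (4S)-4-(2-methylbut-3-en-2-yl)cyclohex-2-en-1-one, via keto aldehyde 3 (not isolated)
Conditions: (R)-α,α-diphenylprolinol trimethylsilyl ether (10 mol %), ethyl 3,4-dihydroxybenzoate (20 mol %), neat, 4 °C; then TsOH·H2O (10 mol %), toluene, 60 °C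
Reagents that add atoms: none
Why: Enamine-catalysed Michael addition of the neopentyl-type aldehyde to the vinyl ketone followed by intramolecular aldol condensation (organocatalytic Robinson-type annulation) should give the 4-substituted enone, the C5 stereocentre being set by the (R)-catalyst, whose diaryl(silyloxy)methyl group shields one enamine face so that the (2R)-aldehyde and from it the (4S)-enone is expected.

Step 2
Reactants: 4 (4S)-4-(2-methylbut-3-en-2-yl)cyclohex-2-en-1-one
Product: 5 trimethyl{[(3R,4S)-3-methyl-4-(2-methylbut-3-en-2-yl)cyclohex-1-en-1-yl]oxy}silane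
Conditions: Me2CuLi, TMSCl, THF, −78 °C; then Et3N
Reagents that add atoms: Me2CuLi ([Li+].C[Cu-]C); TMSCl (C[Si](C)(C)Cl)
Why: Silyl-chloride-accelerated conjugate addition of the Gilman cuprate should place the future C20 methyl on C10 anti to the bulky C5 substituent (a transient stereocentre that step 3 removes) and trap the enolate regiospecifically as its silyl enol ether.

Step 3
Reactants: 5 trimethyl{[(3R,4S)-3-methyl-4-(2-methylbut-3-en-2-yl)cyclohex-1-en-1-yl]oxy}silane
Product: 6 (4S)-3-methyl-4-(2-methylbut-3-en-2-yl)cyclohex-2-en-1-one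
Conditions: Pd(OAc)2 (1.1 equiv), MeCN, rt
Reagents that add atoms: none
Why: Saegusa–Ito oxidation (palladation of the silyl enol ether, then β-hydride elimination of the only available β-hydrogen at C10) should return the enone with the methyl now on the β-carbon, leaving C5 and the hindered vinyl group untouched.

Step 4
Reactants: 6 (4S)-3-methyl-4-(2-methylbut-3-en-2-yl)cyclohex-2-en-1-one; 7 tert-butyl[(1-methoxyethenyl)oxy]dimethylsilane
Product: 8 methyl 2-[(1R,6R)-3-{[tert-butyl(dimethyl)silyl]oxy}-1-methyl-6-(2-methylbut-3-en-2-yl)cyclohex-2-en-1-yl]acetate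
Conditions: Tf2NH (5 mol %), CH2Cl2, −78 → −40 °C; then Et3N
Reagents that add atoms: none
Why: Mukaiyama–Michael addition under silyl triflimide catalysis should form the quaternary C10 because the acetate-derived ketene acetal is an unhindered π-nucleophile that attacks axially on the face opposite the pseudoaxial 1,1-dimethylallyl group on C5 (arm trans to that group, methyl cis), and silyl transfer delivers the regiodefined C8–C9 silyl enol ether.

Step 5
Reactants: 8 methyl 2-[(1R,6R)-3-{[tert-butyl(dimethyl)silyl]oxy}-1-methyl-6-(2-methylbut-3-en-2-yl)cyclohex-2-en-1-yl]acetate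
Product: 9 tert-butyl{[(3R,4R)-3-(2-methoxyprop-2-en-1-yl)-3-methyl-4-(2-methylbut-3-en-2-yl)cyclohex-1-en-1-yl]oxy}dimethylsilane
Conditions: Cp2TiMe2 (3 equiv), toluene, 70 °C, dark
Reagents that add atoms: Cp2TiMe2 (C[Ti](C)(C1C=CC=C1)C1C=CC=C1)
Why: Petasis methylenation should convert the ester carbonyl into the 2-methoxyallyl enol ether, since the non-basic titanium methylidene tolerates the silyl enol ether and the alkenes and touches no stereocentre.

Step 6
Reactants: 9 tert-butyl{[(3R,4R)-3-(2-methoxyprop-2-en-1-yl)-3-methyl-4-(2-methylbut-3-en-2-yl)cyclohex-1-en-1-yl]oxy}dimethylsilane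
Product: 10 tert-butyl{[(4aR,8aR)-7-methoxy-5,5,8a-trimethyl-3,4,4a,5,8,8a-hexahydronaphthalen-2-yl]oxy}dimethylsilane
Conditions: second-generation Grubbs catalyst RuCl2(H2IMes)(PCy3)(=CHPh) (10 mol %), toluene (0.005 M), 80 °C, argon sparge
Reagents that add atoms: none
Why: The ruthenium carbene should load onto the monosubstituted vinyl group at C4, the tethered 1,1-disubstituted enol ether then enters a [2+2] cycloaddition–cycloreversion and ethene leaves, so that C2 (the former ester carbon) and C3 (the inner vinyl carbon) are joined as the C2=C3 bond of a cyclic methyl enol ether. The closest known reaction type is enol ether–olefin ring-closing metathesis, as used to turn olefinic esters into cyclic enol ethers after methylenation. Ring A closes as a six-membered carbocycle by metathesis of two exocyclic alkene termini held on the adjacent ring B carbons C5 and C10. No stereocentre is formed; the trans arrangement of the two arms set in steps 1 and 4 puts both equatorial on ring B and so fixes the trans ring fusion on closure. The step needs chemoselectivity among four C=C bonds and closure over oligomerisation: the trisubstituted silyl enol ether of ring B is inert to the catalyst, the geminal methyls on C4 and the quaternary C10 bias the arms toward each other, and high dilution with removal of ethene drives the closure. The position of the oxygen is not a selectivity issue, because the enol ether carbon is C2 by construction.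

Step 7
Reactants: 10 tert-butyl{[(4aR,8aR)-7-methoxy-5,5,8a-trimethyl-3,4,4a,5,8,8a-hexahydronaphthalen-2-yl]oxy}dimethylsilane; 11 3-(trimethylsilyl)but-3-en-2-one
Product: 14 (1S,4aR,8aR)-7-methoxy-5,5,8a-trimethyl-1-(3-oxobutyl)-3,4,4a,5,8,8a-hexahydronaphthalen-2(1H)-one, via lithium enolate 12 (not isolated), via α-silyl diketone 13 (not isolated)
Conditions: MeLi, THF, 0 °C → rt; then 11, −78 °C; then NaOMe (0.2 equiv), MeOH, 0 °C → rt
Reagents that add atoms: none
Why: MeLi should cleave only the silyl enol ether to the regiodefined C8–C9 lithium enolate, which undergoes Michael addition to the α-silyl vinyl ketone (the Michael half of a Robinson annulation, the silyl group suppressing polymerisation), and methoxide then removes the silyl group and equilibrates C9 to the expected more stable epimer with the equatorial side chain cis to the C10 methyl.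

Step 8
Reactants: 14 (1S,4aR,8aR)-7-methoxy-5,5,8a-trimethyl-1-(3-oxobutyl)-3,4,4a,5,8,8a-hexahydronaphthalen-2(1H)-one; 15 triethyl phosphonoacetate
Product: 16 ethyl (2E)-5-[(1S,4aR,8aR)-7-methoxy-5,5,8a-trimethyl-2-oxo-1,2,3,4,4a,5,8,8a-octahydronaphthalen-1-yl]-3-methylpent-2-enoate
Conditions: NaH, THF, 0 → 45 °C
Reagents that add atoms: none
Why: Horner–Wadsworth–Emmons olefination should take place at the unhindered methyl ketone and not at the C8 ketone flanked by C9 and the quaternary C10, and is expected to favour the E ester (the minor Z isomer to be removed by chromatography).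

Step 9
Reactants: 16 ethyl (2E)-5-[(1S,4aR,8aR)-7-methoxy-5,5,8a-trimethyl-2-oxo-1,2,3,4,4a,5,8,8a-octahydronaphthalen-1-yl]-3-methylpent-2-enoate
Product: 17 ethyl (2E)-5-[(1S,4aR,8aR)-7-methoxy-5,5,8a-trimethyl-2-{[(trifluoromethyl)sulfonyl]oxy}-1,4,4a,5,8,8a-hexahydronaphthalen-1-yl]-3-methylpent-2-enoate
Conditions: KN(SiMe3)2 (1.05 equiv), THF, −78 °C; then PhNTf2, −78 → 0 °C
Reagents that add atoms: PhNTf2 (O=S(=O)(N(c1ccccc1)S(=O)(=O)C(F)(F)F)C(F)(F)F)
Why: Kinetic deprotonation of the ketone at the unhindered C7 methylene (not at the tertiary C9, whose configuration is therefore kept) followed by O-triflation should give the C7=C8 enol triflate, the enoate being deprotonated more slowly than the ketone.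

Step 10
Reactants: 17 ethyl (2E)-5-[(1S,4aR,8aR)-7-methoxy-5,5,8a-trimethyl-2-{[(trifluoromethyl)sulfonyl]oxy}-1,4,4a,5,8,8a-hexahydronaphthalen-1-yl]-3-methylpent-2-enoate
Product: 19 ethyl (2E)-3-methyl-5-[(1R,4aR,8aR)-2,5,5,8a-tetramethyl-7-oxo-1,4,4a,5,6,7,8,8a-octahydronaphthalen-1-yl]pent-2-enoate, via methylated enol ether 18 (not isolated)
Conditions: MeZnCl, Pd(PPh3)4 (5 mol %), THF, 50 °C; then 1 M HCl, THF, 0 °C → rt
Reagents that add atoms: MeZnCl (C[Zn]Cl); water (O)
Why: Negishi coupling of the enol triflate should install the C8 methyl with the C7=C8 double bond in place while tolerating the ester, and dilute acid in the work-up hydrolyses the ring A methyl enol ether to the 2-ketone without moving the trisubstituted alkenes.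

Step 11
Reactants: 19 ethyl (2E)-3-methyl-5-[(1R,4aR,8aR)-2,5,5,8a-tetramethyl-7-oxo-1,4,4a,5,6,7,8,8a-octahydronaphthalen-1-yl]pent-2-enoate
Product: 20 (2E)-5-[(1R,4aR,7S,8aR)-7-hydroxy-2,5,5,8a-tetramethyl-1,4,4a,5,6,7,8,8a-octahydronaphthalen-1-yl]-3-methylpent-2-en-1-ol
Conditions: i-Bu2AlH (5 equiv), CH2Cl2, −78 → 0 °C; aq. sodium potassium tartrate
Reagents that add atoms: none
Why: The aluminium hydride reduces the enoate 1,2 to the allylic alcohol and the C2 ketone under steric approach control, hydride entering from the face opposite the syn-axial methyls on C4 and C10, so that the axial alcohol cis to the C10 methyl (the 2S centre) is expected.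

Step 12
Reactants: 20 (2E)-5-[(1R,4aR,7S,8aR)-7-hydroxy-2,5,5,8a-tetramethyl-1,4,4a,5,6,7,8,8a-octahydronaphthalen-1-yl]-3-methylpent-2-en-1-ol
Product: 21 (2E)-5-[(1R,4aR,7S,8aR)-7-(acetyloxy)-2,5,5,8a-tetramethyl-1,4,4a,5,6,7,8,8a-octahydronaphthalen-1-yl]-3-methylpent-2-en-1-yl acetate
Conditions: Ac2O, pyridine, DMAP (cat.), CH2Cl2, rt → 40 °C
Reagents that add atoms: Ac2O (CC(=O)OC(C)=O)
Why: DMAP-catalysed acylation should esterify both the primary allylic and the hindered axial secondary hydroxyl with retention at C2, giving the diacetate.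

Compound list
1 | 3,3-dimethylpent-4-enal | O=CCC(C)(C)C=C | starting material
2 | but-3-en-2-one | CC(=O)C=C | starting material
3 | (2R)-2-(2-methylbut-3-en-2-yl)-5-oxohexanal | O=C[C@@H](C(C)(C)C=C)CCC(C)=O | intermediate
4 | (4S)-4-(2-methylbut-3-en-2-yl)cyclohex-2-en-1-one | O=C1C=C[C@@H](C(C)(C)C=C)CC1 | intermediate
5 | trimethyl{[(3R,4S)-3-methyl-4-(2-methylbut-3-en-2-yl)cyclohex-1-en-1-yl]oxy}silane (3,4-trans) | C[Si](C)(C)OC1=C[C@H](C)[C@@H](C(C)(C)C=C)CC1 | intermediate
6 | (4S)-3-methyl-4-(2-methylbut-3-en-2-yl)cyclohex-2-en-1-one | O=C1C=C(C)[C@@H](C(C)(C)C=C)CC1 | intermediate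
7 | tert-butyl[(1-methoxyethenyl)oxy]dimethylsilane | C=C(OC)O[Si](C)(C)C(C)(C)C | starting material
8 | methyl 2-[(1R,6R)-3-{[tert-butyl(dimethyl)silyl]oxy}-1-methyl-6-(2-methylbut-3-en-2-yl)cyclohex-2-en-1-yl]acetate | C1=C(O[Si](C)(C)C(C)(C)C)CC[C@H](C(C)(C)C=C)[C@@]1(C)CC(=O)OC | intermediate
9 | tert-butyl{[(3R,4R)-3-(2-methoxyprop-2-en-1-yl)-3-methyl-4-(2-methylbut-3-en-2-yl)cyclohex-1-en-1-yl]oxy}dimethylsilane | C1=C(O[Si](C)(C)C(C)(C)C)CC[C@H](C(C)(C)C=C)[C@@]1(C)CC(OC)=C | intermediate
10 | tert-butyl{[(4aR,8aR)-7-methoxy-5,5,8a-trimethyl-3,4,4a,5,8,8a-hexahydronaphthalen-2-yl]oxy}dimethylsilane (trans-fused) | C1=C(O[Si](C)(C)C(C)(C)C)CC[C@@H]2C(C)(C)C=C(OC)C[C@@]12C | intermediate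
11 | 3-(trimethylsilyl)but-3-en-2-one | CC(=O)C(=C)[Si](C)(C)C | starting material
12 | lithium (4aR,8aR)-7-methoxy-5,5,8a-trimethyl-3,4,4a,5,8,8a-hexahydronaphthalen-2-olate | C1=C(O[Li])CC[C@@H]2C(C)(C)C=C(OC)C[C@@]12C | intermediate
13 | (4aR,8aR)-7-methoxy-5,5,8a-trimethyl-1-[3-oxo-2-(trimethylsilyl)butyl]-3,4,4a,5,8,8a-hexahydronaphthalen-2(1H)-one (mixture at ring C1 and at the silylated carbon) | CC(=O)C([Si](C)(C)C)CC1C(=O)CC[C@@H]2C(C)(C)C=C(OC)C[C@@]12C | intermediate
14 | (1S,4aR,8aR)-7-methoxy-5,5,8a-trimethyl-1-(3-oxobutyl)-3,4,4a,5,8,8a-hexahydronaphthalen-2(1H)-one | CC(=O)CC[C@@H]1C(=O)CC[C@@H]2C(C)(C)C=C(OC)C[C@@]12C | intermediate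
15 | triethyl phosphonoacetate | CCOC(=O)CP(=O)(OCC)OCC | starting material
16 | ethyl (2E)-5-[(1S,4aR,8aR)-7-methoxy-5,5,8a-trimethyl-2-oxo-1,2,3,4,4a,5,8,8a-octahydronaphthalen-1-yl]-3-methylpent-2-enoate | CCOC(=O)/C=C(\C)CC[C@@H]1C(=O)CC[C@@H]2C(C)(C)C=C(OC)C[C@@]12C | intermediate
17 | ethyl (2E)-5-[(1S,4aR,8aR)-7-methoxy-5,5,8a-trimethyl-2-{[(trifluoromethyl)sulfonyl]oxy}-1,4,4a,5,8,8a-hexahydronaphthalen-1-yl]-3-methylpent-2-enoate | CCOC(=O)/C=C(\C)CC[C@@H]1C(OS(=O)(=O)C(F)(F)F)=CC[C@@H]2C(C)(C)C=C(OC)C[C@@]12C | intermediate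
18 | ethyl (2E)-5-[(1R,4aR,8aS)-7-methoxy-2,5,5,8a-tetramethyl-1,4,4a,5,8,8a-hexahydronaphthalen-1-yl]-3-methylpent-2-enoate | CCOC(=O)/C=C(\C)CC[C@@H]1C(C)=CC[C@@H]2C(C)(C)C=C(OC)C[C@@]12C | intermediate
19 | ethyl (2E)-3-methyl-5-[(1R,4aR,8aR)-2,5,5,8a-tetramethyl-7-oxo-1,4,4a,5,6,7,8,8a-octahydronaphthalen-1-yl]pent-2-enoate | CCOC(=O)/C=C(\C)CC[C@@H]1C(C)=CC[C@@H]2C(C)(C)CC(=O)C[C@@]12C | intermediate
20 | (2E)-5-[(1R,4aR,7S,8aR)-7-hydroxy-2,5,5,8a-tetramethyl-1,4,4a,5,6,7,8,8a-octahydronaphthalen-1-yl]-3-methylpent-2-en-1-ol | OC/C=C(\C)CC[C@@H]1C(C)=CC[C@@H]2C(C)(C)C[C@H](O)C[C@@]12C | intermediate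
21 | (2E)-5-[(1R,4aR,7S,8aR)-7-(acetyloxy)-2,5,5,8a-tetramethyl-1,4,4a,5,6,7,8,8a-octahydronaphthalen-1-yl]-3-methylpent-2-en-1-yl acetate; in labdane numbering (2S,5R,9R,10R)-labda-7,13E-diene-2,15-diyl diacetate | CC(=O)OC/C=C(\C)CC[C@@H]1C(C)=CC[C@@H]2C(C)(C)C[C@H](OC(C)=O)C[C@@]12C | target

Total step count: 12. Longest linear sequence: 12 steps (1 → 21).

Steps most likely to fail

Step 6. The ruthenium carbene may be diverted into an unreactive alkoxycarbene by the enol ether, or may load too slowly onto the vinyl group at the quaternary carbon, so that catalyst decay or intermolecular coupling outruns ring closure. The fallback sets out from 8 and comes back at 10 without a new compound (F0). A titanium ethylidene made by the Takai–Utimoto protocol (TiCl4, Zn, PbCl2 (cat.), CH3CHBr2, TMEDA, THF/CH2Cl2) should exchange onto the vinyl group with loss of propene and then olefinate the ester carbonyl within the same molecule, closing ring A as the same methyl enol ether by carbonyl–olefin metathesis.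

Step 4. Attack on the fully substituted β-carbon next to the branched C5 substituent may be too slow, so that silyl transfer to the carbonyl oxygen without C–C bond formation, or 1,2-addition, takes over. The fallback sets out from 6 and comes back at 19; it brings the C1–C2 unit in as an allyl group through a smaller copper nucleophile and adds the C2 oxygen late. CH2=CHCH2MgBr/CuBr·SMe2/TMSCl (THF, −78 °C) should give the allylated trimethylsilyl enol ether F1. Mukaiyama–Michael addition of F1 to 2 (TiCl4, CH2Cl2, −78 °C) should give the diketone F2, and olefination with 15 (NaH, THF; then NaOEt, EtOH to equilibrate C9) the keto ester F3. KN(SiMe3)2/PhNTf2 should then give the enol triflate F4, and MeZnCl/Pd(PPh3)4 the tetraene ester F5. Tsuji–Wacker oxidation (PdCl2, CuCl, O2, DMF/H2O), expected to spare the vinyl group on the quaternary carbon, should give the methyl ketone F6, and LiN(i-Pr)2/TBSCl (THF, −78 °C) the terminal silyl enol ether F7. Ring-closing metathesis with the second-generation Grubbs catalyst should give the cyclic silyl enol ether F8, whose hydrolysis (1 M HCl, THF) leads to 19.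

Step 7. Anionic polymerisation of the vinyl ketone, proton exchange between enolate and adduct, or aldol closure of the 1,5-diketone during desilylation may erode the yield, and the C9 equilibrium may be less one-sided than expected. The fallback sets out from 10 and comes back at 16; it avoids the diketone by bringing in the whole five-carbon chain. The lithium enolate from 10 (MeLi, THF) should add in 1,6-fashion to ethyl (2E)-3-methylpenta-2,4-dienoate (THF/DMPU, −78 °C) to give the deconjugated ester F9 as a mixture of alkene isomers. NaOEt/EtOH should then move the double bond into conjugation and equilibrate C9, giving 16.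

Further compounds
F0 | step 6 | none | none
F1 | step 4 | trimethyl{[(3R,4R)-3-methyl-4-(2-methylbut-3-en-2-yl)-3-(prop-2-en-1-yl)cyclohex-1-en-1-yl]oxy}silane | C1=C(O[Si](C)(C)C)CC[C@H](C(C)(C)C=C)[C@@]1(C)CC=C
F2 | step 4 | (2S,3R,4R)-3-methyl-4-(2-methylbut-3-en-2-yl)-2-(3-oxobutyl)-3-(prop-2-en-1-yl)cyclohexan-1-one | CC(=O)CC[C@@H]1C(=O)CC[C@H](C(C)(C)C=C)[C@@]1(C)CC=C
F3 | step 4 | ethyl (2E)-3-methyl-5-[(1S,2R,3R)-2-methyl-3-(2-methylbut-3-en-2-yl)-6-oxo-2-(prop-2-en-1-yl)cyclohexyl]pent-2-enoate | CCOC(=O)/C=C(\C)CC[C@@H]1C(=O)CC[C@H](C(C)(C)C=C)[C@@]1(C)CC=C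
F4 | step 4 | ethyl (2E)-3-methyl-5-[(1S,5R,6R)-6-methyl-5-(2-methylbut-3-en-2-yl)-6-(prop-2-en-1-yl)-2-{[(trifluoromethyl)sulfonyl]oxy}cyclohex-2-en-1-yl]pent-2-enoate | CCOC(=O)/C=C(\C)CC[C@@H]1C(OS(=O)(=O)C(F)(F)F)=CC[C@H](C(C)(C)C=C)[C@@]1(C)CC=C
F5 | step 4 | ethyl (2E)-5-[(1R,5R,6S)-2,6-dimethyl-5-(2-methylbut-3-en-2-yl)-6-(prop-2-en-1-yl)cyclohex-2-en-1-yl]-3-methylpent-2-enoate | CCOC(=O)/C=C(\C)CC[C@@H]1C(C)=CC[C@H](C(C)(C)C=C)[C@@]1(C)CC=C
F6 | step 4 | ethyl (2E)-5-[(1R,5R,6S)-2,6-dimethyl-5-(2-methylbut-3-en-2-yl)-6-(2-oxopropyl)cyclohex-2-en-1-yl]-3-methylpent-2-enoate | CCOC(=O)/C=C(\C)CC[C@@H]1C(C)=CC[C@H](C(C)(C)C=C)[C@@]1(C)CC(C)=O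
F7 | step 4 | ethyl (2E)-5-[(1R,5R,6S)-6-(2-{[tert-butyl(dimethyl)silyl]oxy}prop-2-en-1-yl)-2,6-dimethyl-5-(2-methylbut-3-en-2-yl)cyclohex-2-en-1-yl]-3-methylpent-2-enoate | CCOC(=O)/C=C(\C)CC[C@@H]1C(C)=CC[C@H](C(C)(C)C=C)[C@@]1(C)CC(=C)O[Si](C)(C)C(C)(C)C
F8 | step 4 | ethyl (2E)-5-[(1R,4aR,8aS)-7-{[tert-butyl(dimethyl)silyl]oxy}-2,5,5,8a-tetramethyl-1,4,4a,5,8,8a-hexahydronaphthalen-1-yl]-3-methylpent-2-enoate | CCOC(=O)/C=C(\C)CC[C@@H]1C(C)=CC[C@@H]2C(C)(C)C=C(O[Si](C)(C)C(C)(C)C)C[C@@]12C
F9 | step 7 | ethyl 5-[(4aR,8aR)-7-methoxy-5,5,8a-trimethyl-2-oxo-1,2,3,4,4a,5,8,8a-octahydronaphthalen-1-yl]-3-methylpent-3-enoate (alkene isomers, C1 epimers) | CCOC(=O)CC(C)=CCC1C(=O)CC[C@@H]2C(C)(C)C=C(OC)C[C@@]12C
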